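| setting | Monday's | Saturday's | Tuesday's | south-east | north-east | east |
|---|---|---|---|---|---|---|
| electrophile | 0.050 M | 0.025 M | 0.10 M | 0.050 M | 0.050 M | 0.050 M |
| nucleophile | 0.045 M | 0.045 M | 0.045 M | 0.0450 M | 0.0450 M (fed, over 5.0 min) | 0.0450 M |
| free base | 0.025 M | 0.025 M | 0.025 M | 0.0250 M (fed, over 5.0 min) | 0.0250 M | 0.0250 M |
| remark | run made earlier | run made earlier | run made earlier | all else is in the flask from the start; the feed brings no volume worth counting | all else is in the flask from the start; the feed brings no volume worth counting | everything together at the start |
| time |  |  |  | 12 min | 12 min | 12 min |

- Monday's (time / min: target / %): 1.00: 19.0; 1.33: 21.7; 2.00: 25.2; 3.00: 29.9; 5.00: 34.7; 8.00: 36.6; 12.0: 37.6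
- Saturday's (time / min: target / %): 2.00: 28.7; 4.00: 36.6; 6.00: 40.3; 8.00: 42.7; 10.0: 44.5; 12.0: 45.5; 15.0: 46.5
- Tuesday's (time / min: target / %): 0.833: 14.6; 2.00: 20.7; 4.00: 26.0; 6.00: 26.2; 8.00: 26.4; 12.0: 27.0; 15.0: 27.7

(standard deviation of a reading: 0.5 percentage points)

- the flask with the highest amount of target, in percent of the electrophile charged ("all alike" if they lie within 1.5 percentage points) (south-east / north-east / east / all alike)
- final target, as a percentage of the electrophile charged, in south-east
- final target, as a percentage of the electrophile charged, in north-east
- final target, as a percentage of the electrophile charged, in east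

I began with an easy count: I took each target to cost one nucleophile, so whatever of the nucleophile charge had not become target by the last reading was waste. Waste per target, W, is a selectivity factor turned upside down. I multiplied it by electrophile charged over nucleophile charged and called the product λ 1.55. It read 1.55 on Monday's run, 1.59 on Saturday's and 1.39 on Tuesday's, so I froze it. Target is then the nucleophile charge over (1 + W). Monday's λ returned 47.5% for Saturday's run, which read 46.5%, and 26.5% for Tuesday's, which read 27.7%. But Tuesday's target stood near 0.0260 M from 4.00 min, beside the base charge of 0.025 M, so I trusted the number below that charge, 50.0% of the electrophile here.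

East repeats Monday's recipe, so W was 1.39, and I kept 37.6% for east and for south-east, whose feed changes neither charge. In a flask charged at once, I took the nucleophile to fall from its charge towards zero, a mean of 0.5 of the charge. Monday's target reached half of its last reading at 1.00 min, giving a time constant τ of 1.44 min. Because τ is shorter than the feed, I held the fed level at τ/5.0 min of the charge, so W fell to 0.804. North-east therefore came to 49.9%, above the others.

The forecast named east, with 37% for south-east, 32% for north-east and 37.6% for east; of north-east it said: “Feeding nucleophile leaves base decaying while nucleophile is scarce.” My reckoning parted from it on north-east.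

The flasks gave 39.7% in south-east, 47.8% in north-east and 37.6% in east, so north-east held the most.

    electrophile + nucleophile → acid set free + target (k = 0.160 /M/s)
    nucleophile + acid set free ⇌ protonated nucleophile, settled at all times (K = 590 /M)
    acid set free + free base ⇌ salt of the base (K = 9.60 × 10⁵ /M, k = 16.0 /M/s)
    2 nucleophile → self-condensation product (k = 0.310 /M/s)

Counting two nucleophile per self-condensation product, waste per target came to 1.38 in east and 0.833 in north-east, against my 1.39 and 0.804. I then took λ to a neighbour of east charged with 0.011 M of nucleophile. There W became 0.341, and target 16.4% of the electrophile. That flask gave 15.8%, with 84% of its electrophile left.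

Readings and results were generated by integration on assumed constants; the scatter is artificial.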